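Whatever a flask does, each unit of J charged stands either as J or as L, and if each G begins one chain, the chains begun cannot outnumber the G charged.

| flask | J | G | remark | time |
|---|---|---|---|---|
| Saturday's | 0.50 M | 6 mM | run made earlier |  |
| Tuesday's | 0.50 M | 9 mM | run made earlier |  |
| Sunday's | 0.25 M | 12 mM | run made earlier |  |
| green | 0.50 M | 12 mM |  | 4.0 h |
| blue | 0.50 M | 12 mM |  | 8.0 h |

| run | time / h | L / % |
|---|---|---|
| Saturday's | 0.417 | 2 |
| Saturday's | 1.00 | 4 |
| Saturday's | 2.00 | 11 |
| Saturday's | 3.00 | 26 |
| Tuesday's | 0.250 | 2 |
| Tuesday's | 0.667 | 0 |
| Tuesday's | 1.33 | 13 |
| Tuesday's | 3.00 | 35 |
| Sunday's | 0.250 | 0 |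
| Sunday's | 0.667 | 8 |
| Sunday's | 1.33 | 15 |
| Sunday's | 3.00 | 43 |

(standard deviation of a reading: 2 percentage points)

1. which of the two ends with the longer chains by the average number of monomer units in a chain (chains begun, living or dead) ("neither" if they lie within 10%) (green / blue / neither)
2. average number of monomer units in a chain (chains begun, living or dead) at the end, green
3. average number of monomer units in a chain (chains begun, living or dead) at the end, blue

- the average divides the monomer in chains by the number of chains begun, living and dead together
- the earlier runs do not show the number of chains; that part of a forecast is a guess

So I took J charged per G charged, 41.7 units for green and blue alike, as the yardstick length. It is a reference and no upper limit, because the average length is this yardstick times the share of J in chains, divided by the share of G begun, and a flask with less of its G begun than of its J converted stands above it. That share of G cannot pass one, so yardstick times conversion is a floor, and I needed the conversion.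

Sunday's run has the G of green and blue but less J, and that was my first doubt. Taking the decay exponent as the natural log of J charged over J remaining, Sunday's reached 0.562 at 3.00 h. That is 1.30 times Tuesday's for 1.33 times the G, so the fractional decay seemed to follow G and not J, within the scatter, and I took Sunday's curve over.

Replacing that curve by its mean rate, 0.187 h⁻¹, gave green 52.7%. But the curve bends upward: its last stretch ran at 0.239 h⁻¹, a pseudo-first-order decay with a time constant of 4.18 h. Carrying that slope forward gave 55.1% for green and 82.8% for blue, so the floors were 23.0 and 34.5. The objection was that the slope may still rise and that some G may not have begun, but both push the length up. I therefore expected both flasks above their floors, with blue ahead by a ratio of 1.50, though the readings do not show the chain count.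

The forecast read the runs as “slow initiation feeding living chains” and said blue, with 29 for green and 38 for blue, above my floors.

The flask gave blue, with 25.0 for green and 36.3 for blue, so the forecast's green stood at 1.16 times the flask's.

    J + E → Q + L (k = 1.40 L mol⁻¹ min⁻¹)
    J + Q → L + Q, rate k2*[Q]*[J] (k = 0.420 L mol⁻¹ min⁻¹)
    G → E (k = 0.0120 min⁻¹)

In green at 4.00 h, Q held 94.2% of the G charged and L held 56.5% of the J, so the yardstick gives 25.0. Blue's chains were longer because it ran longer: held to green's time, blue's length falls to 25.0. For the neighbour of green with G at 0.020 M, the yardstick becomes 25.0, and its L of 75.1% over 94.0% begun gives 20.0. The computed length there is 20.0.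

The readings were computed on assumed constants.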